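**Retrosynthetic overview**

1. Magnolol 1 (bought) already contains rings A–B of the target, so the only disconnection is the honokiol-type B–C biaryl bond: ortho carbon of the ring-B phenol to para carbon of the ring-C phenol.
2. Both ends of that bond are innately nucleophilic, so ring B is used with reversed polarity. PhI(OAc)2/MeOH converts one ring of 1, through aryloxy-λ3-iodane 2, into p-quinol methyl ether 3, an aryl-cation (vinylogous enolonium) equivalent that keeps its allyl group.
3. Unprotected 2-allylphenol 4 (bought) attacks C6 of 3 through its para carbon with SN2′ loss of methanol; dienone 5 then tautomerises to simonsinol 6.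
4. No ring is constructed: all three benzene rings are bought. Ring B is dearomatised in step 1 and rearomatised in step 2, without protecting groups.

Assumption: simonsinol has no stereocentre and no configurationally stable biaryl axis, so there is no enantiomer to select; magnolol (Magnolia-bark isolate sold in bulk) is taken as a cheap commercial starting material.

**Route**

Step 1  
Reactants: 1 magnolol (5,5'-diallyl-[1,1'-biphenyl]-2,2'-diol)  
Product: 3 rac-4-allyl-2-(5-allyl-2-hydroxyphenyl)-4-methoxycyclohexa-2,5-dien-1-one (mono-p-quinol methyl ether of magnolol), via aryloxy-λ3-iodane 2 (not isolated)  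
Conditions: PhI(OAc)2 (0.9 equiv, added over 20 min), MeOH (0.03 M), −10 → 0 °C, 30 min; aq NaHCO3; fast column on Et3N-washed silica, recovered 1 recycled  
Reagents that add atoms: methanol (CO)  
Why: PhI(OAc)2/MeOH oxidative dearomatisation of a 4-alkylphenol to its p-quinol methyl ether: ligand exchange gives 2, methanol adds to the allyl-bearing para carbon as PhI leaves, the terminal alkenes are inert to iodine(III) in MeOH, and a slight deficit of oxidant limits oxidation of the second ring; the C4 stereocentre forms racemic and is erased in step 2.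

Step 2  
Reactants: 3 rac-4-allyl-2-(5-allyl-2-hydroxyphenyl)-4-methoxycyclohexa-2,5-dien-1-one, 4 2-allylphenol  
Product: 6 simonsinol, via cyclohexa-2,4-dienone 5 (not isolated)  
Conditions: 3 added over 30 min to 4 (5 equiv), MsOH (10 mol %), HFIP–CH2Cl2 (4:1), −20 → 0 °C; NaHCO3 quench; excess 4 recovered  
Reagents that add atoms: none  
Why: Proposed new method: protonation of the tertiary methoxy group in strongly ionising, weakly nucleophilic HFIP turns 3 into a ring-B phenoxonium (aryl-cation) equivalent in which C4 is quaternary and C2 is blocked by ring A, so the para carbon of 4 (its OH hydrogen-bonded to HFIP, its ortho site more hindered) attacks C6 in SN2′ fashion with loss of MeOH and dienone 5 aromatises irreversibly by tautomerisation, whereas conjugate adducts at C3/C5 are reversible and cannot aromatise; the closest known reaction types are the Brønsted-acid-promoted α-arylation of p-quinone monoacetals with phenols in fluoroalcohols and the PhI(OAc)2/HFIP "aromatic-ring umpolung" arylation of 4-alkylphenols; the allyl groups survive catalytic acid at ≤0 °C and no stereocentre remains in 6.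

**Compound list**

1 | magnolol (5,5'-diallyl-[1,1'-biphenyl]-2,2'-diol) | C=CCc1ccc(O)c(-c2cc(CC=C)ccc2O)c1 | starting material  
2 | acetoxy(phenyl)-λ3-iodanyl mono-aryl ether of magnolol | CC(=O)OI(Oc1ccc(CC=C)cc1-c1cc(CC=C)ccc1O)c1ccccc1 | intermediate (not isolated)  
3 | rac-4-allyl-2-(5-allyl-2-hydroxyphenyl)-4-methoxycyclohexa-2,5-dien-1-one | C=CCC1(OC)C=CC(=O)C(-c2cc(CC=C)ccc2O)=C1 | intermediate  
4 | 2-allylphenol | C=CCc1ccccc1O | starting material  
5 | rac-4-allyl-2-(5-allyl-2-hydroxyphenyl)-6-(3-allyl-4-hydroxyphenyl)cyclohexa-2,4-dien-1-one | C=CCC1=CC(c2ccc(O)c(CC=C)c2)C(=O)C(-c2cc(CC=C)ccc2O)=C1 | intermediate (not isolated)  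
6 | simonsinol | C=CCc1ccc(O)c(-c2cc(CC=C)cc(-c3ccc(O)c(CC=C)c3)c2O)c1 | target

**Totals and risks**

Total step count: 2. Longest linear sequence: 2.

The route has only two steps, so both are ranked, the riskier first; there is no third.

Step 2 (most likely to fail). The acid may trigger allyl [3,3]/[1,2] shifts in 3 or closure of the neighbouring ring-A hydroxyl onto the dienone. Ring C may also attack through its ortho carbon or its oxygen, or the product may be arylated again. The fallback makes the B–C bond by cross-coupling instead; it sets out from 1 and comes back to the route at 6. Compound 1 is mono-brominated ortho to one hydroxyl (NBS 1.0 equiv, cat. i-Pr2NH, CH2Cl2, −78 → 0 °C) to give 3-bromomagnolol F1. Purchased 2-allyl-4-bromophenol F2 is converted by Miyaura borylation (B2pin2, KOAc, cat. Pd(dppf)Cl2, dioxane, 80 °C) into 2-allyl-4-(pinacolboryl)phenol F3. Protecting-group-free Suzuki–Miyaura coupling of F1 with F3 (cat. SPhos-Pd, K3PO4, THF/H2O, 40 °C) gives 6 directly.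

Step 1. Oxidation may not stop at one ring (bis-dienone), or the free hydroxyl beside the dienone may make 3 too labile to isolate. The fallback masks one hydroxyl first; it sets out from 1 and comes back to the route at 6. Compound 1 with TBSCl (1.0 equiv), imidazole, CH2Cl2/DMF, 0 °C gives mono-TBS magnolol F4, the first silyl group hindering the second silylation. PhI(OAc)2 (1.1 equiv) in MeOH at 0 °C can then be run to full conversion to give silyl-protected quinol ether F5, which has no hydroxyl next to the dienone. Arylation of F5 with 4 under the step 2 conditions gives O-TBS-simonsinol F6, and KHF2 in MeOH at rt cleaves the aryl silyl ether to give 6.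

**Further compounds**

F1 | step 2 | 3-bromomagnolol (5,5'-diallyl-3-bromo-[1,1'-biphenyl]-2,2'-diol) | C=CCc1cc(Br)c(O)c(-c2cc(CC=C)ccc2O)c1  
F2 | step 2 | 2-allyl-4-bromophenol (purchased) | C=CCc1cc(Br)ccc1O  
F3 | step 2 | 2-allyl-4-(4,4,5,5-tetramethyl-1,3,2-dioxaborolan-2-yl)phenol | C=CCc1cc(B2OC(C)(C)C(C)(C)O2)ccc1O  
F4 | step 1 | mono-TBS magnolol (5,5'-diallyl-2'-(tert-butyldimethylsilyloxy)-[1,1'-biphenyl]-2-ol) | C=CCc1ccc(O)c(-c2cc(CC=C)ccc2O[Si](C)(C)C(C)(C)C)c1  
F5 | step 1 | rac-4-allyl-2-[5-allyl-2-(tert-butyldimethylsilyloxy)phenyl]-4-methoxycyclohexa-2,5-dien-1-one | C=CCC1(OC)C=CC(=O)C(-c2cc(CC=C)ccc2O[Si](C)(C)C(C)(C)C)=C1  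
F6 | step 1 | O-TBS-simonsinol (ring-A silyl ether) | C=CCc1ccc(O[Si](C)(C)C(C)(C)C)c(-c2cc(CC=C)cc(-c3ccc(O)c(CC=C)c3)c2O)c1  
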